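**Plan**

1. Retrosynthesis: the two MOM ethers and the quinone oxidation level are removed first. Ring A (the quinone ring) is then cut at C1–C2, C3–C4 and C4–C4a into an aryl(methoxy)carbene chromium complex (ring B plus C1), an alkynylstannane (C2, C3 and the whole side chain) and one CO ligand (C4). The alkyne is cut at the ester C–O bond and at the C(O)–C(sp) bond.
2. Enabling feature: ring A is C1(=O)–C2(R)=C3H–C4(=O) fused at C4a/C8a to a benzene ring with a free ortho position, i.e. carbene carbon + alkyne + CO closed onto an arene. Ring B has identical oxygens at C5 and C8, so C2 and C3 are interchangeable and neither sense of alkyne insertion can give a wrong isomer.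
3. Forward order: the side-chain alkyne (steps 1–5) and the carbene complex (steps 6–7) are made separately. Ring A is closed onto preformed ring B in step 8, oxidised to the quinone in step 9, and the peri phenols are freed in step 10.
4. Stereochemistry: the only stereocentre, (S), is set by catalyst-controlled asymmetric transfer hydrogenation of an alkynyl ketone (step 3); no bond to it is broken afterwards.

Key step: step 8

Remark: locants C1–C8a are those of the 1,4-naphthoquinone of the target with the side chain on C2. The descriptor (S) is constant from compound 6 onward because the order O > sp or sp2 carbon > CH2 > H does not change. The tributylstannyl group is assumed to act as the larger alkyne substituent in the insertion.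

**Route**

Step 1
Reactants: 1 4-methylpent-3-enoic acid
Product: 2 N-methoxy-N,4-dimethylpent-3-enamide
Conditions: CDI, CH2Cl2, 0 °C to rt; then MeNH(OMe)·HCl, rt
Reagents that add atoms: N,O-dimethylhydroxylamine hydrochloride (CNOC.Cl)
Why: Amide formation through the acyl imidazolide (Weinreb amide synthesis) is mild and should leave the β,γ-double bond out of conjugation.

Step 2
Reactants: 2 N-methoxy-N,4-dimethylpent-3-enamide; 3 ethynyltrimethylsilane
Product: 5 6-methyl-1-(trimethylsilyl)hept-5-en-1-yn-3-one, via lithium (trimethylsilyl)acetylide 4 (not isolated)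
Conditions: 3, n-BuLi, THF, −78 °C; then 2, −78 to −20 °C; cold 1 M HCl
Reagents that add atoms: none
Why: Weinreb ketone synthesis: the acetylide adds once and the chelated tetrahedral intermediate persists until the cold quench, which should prevent a second addition and base-induced conjugation of the ynone.

Step 3
Reactants: 5 6-methyl-1-(trimethylsilyl)hept-5-en-1-yn-3-one
Product: 6 (3S)-6-methyl-1-(trimethylsilyl)hept-5-en-1-yn-3-ol
Conditions: Ru[(S,S)-TsNCH(Ph)CH(Ph)NH](p-cymene) (0.5 mol %), i-PrOH, 25 °C
Reagents that add atoms: none
Why: Noyori asymmetric transfer hydrogenation of an α,β-acetylenic ketone: the (S,S)-ligand distinguishes the alkynyl from the alkyl flank in the six-membered metal–ligand bifunctional transition state and should deliver the (S)-carbinol under catalyst control, without reducing alkyne or alkene.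

Step 4
Reactants: 6 (3S)-6-methyl-1-(trimethylsilyl)hept-5-en-1-yn-3-ol; 7 3-methylbut-2-enoic acid
Product: 8 (3S)-6-methyl-1-(trimethylsilyl)hept-5-en-1-yn-3-yl 3-methylbut-2-enoate
Conditions: DCC, DMAP (10 mol %), CH2Cl2, 0 °C to rt
Reagents that add atoms: none
Why: Steglich esterification acylates the secondary propargylic alcohol without breaking the C–O bond of the stereocentre and avoids the ketene pathway that deconjugates the corresponding acid chloride.

Step 5
Reactants: 8 (3S)-6-methyl-1-(trimethylsilyl)hept-5-en-1-yn-3-yl 3-methylbut-2-enoate
Product: 9 (3S)-6-methyl-1-(tributylstannyl)hept-5-en-1-yn-3-yl 3-methylbut-2-enoate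
Conditions: (Bu3Sn)2O (0.55 equiv), TBAF (2 mol %), THF, 60 °C
Reagents that add atoms: bis(tributyltin) oxide (CCCC[Sn](CCCC)(CCCC)O[Sn](CCCC)(CCCC)CCCC)
Why: Fluoride-catalysed silicon-to-tin exchange at an sp carbon is driven by Si–O bond formation and needs no strong base, so ester and stereocentre should survive; the tin is the traceless control element for step 8.

Step 6
Reactants: 10 hydroquinone
Product: 11 1,4-bis(methoxymethoxy)benzene
Conditions: NaH, DMF, 0 °C; MOMCl, 0 °C to rt
Reagents that add atoms: chloromethyl methyl ether (COCCl)
Why: Williamson-type O-alkylation of the bis-phenoxide installs acid-labile acetal ethers that also direct the lithiation of step 7.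

Step 7
Reactants: 11 1,4-bis(methoxymethoxy)benzene; 12 hexacarbonylchromium
Product: 15 pentacarbonyl{[2,5-bis(methoxymethoxy)phenyl](methoxy)methylidene}chromium, via aryllithium 13 (not isolated), via lithium acylchromate 14 (not isolated)
Conditions: n-BuLi, THF, 0 °C; Cr(CO)6, 0 °C to rt; then MeOTf, CH2Cl2, 0 °C
Reagents that add atoms: methyl trifluoromethanesulfonate (COS(=O)(=O)C(F)(F)F)
Why: MOM-directed ortho-lithiation followed by the Fischer carbene synthesis (addition of the aryllithium to a CO ligand, then O-methylation of the acylate) should give the carbene complex; all four ring positions of 11 are equivalent, so regiochemistry is not at issue.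

Step 8
Reactants: 15 pentacarbonyl{[2,5-bis(methoxymethoxy)phenyl](methoxy)methylidene}chromium; 9 (3S)-6-methyl-1-(tributylstannyl)hept-5-en-1-yn-3-yl 3-methylbut-2-enoate
Product: 17 (1S)-1-[4-hydroxy-1-methoxy-5,8-bis(methoxymethoxy)naphthalen-2-yl]-4-methylpent-3-en-1-yl 3-methylbut-2-enoate, via C-stannylated naphthol 16 (not isolated)
Conditions: THF, 55 °C, Ar; then AcOH, air, rt
Reagents that add atoms: none
Why: Dötz benzannulation: thermal loss of one CO from 15 lets the alkyne of 9 insert into the Cr=C bond, the carbene carbon (C1) bonding to the alkyne carbon that carries the side chain (C2) while the tin-bearing carbon (C3) becomes the new chromium-bound carbene carbon; CO insertion at C3 gives a chromium-bound vinylketene (new C3–C4 bond) whose ketene carbon C4 bonds to the free ortho carbon of the aryl group (C4a), tautomerisation gives the stannylated naphthol 16, and AcOH removes the tin. The closest known reaction type is the benzannulation of aryl(alkoxy)carbene chromium complexes with internal alkynes, alkynylstannanes included, in which the stannyl group is a traceless large substituent. One ring (ring A) is closed, by thermal 6π-electrocyclisation of the aryl-conjugated vinylketene onto the only unsubstituted ortho position of the 2,5-dioxygenated aryl group, and aromatisation follows by a hydrogen shift to oxygen. No new stereocentre arises; the (S)-centre lies one atom outside the reacting π-system, no bond to it is broken and the medium is neutral, so it should be retained. The step needs a defined sense of alkyne insertion and CO insertion in preference to capture of the vinylcarbene by the prenyl double bond: the first is expected from the steric demand of SnBu3 (the larger substituent ends next to the CO-derived carbon) and is not product-determining because the equal C5/C8 oxygens make both senses converge on the same quinone in step 9, and the second is the normal course for aryl(alkoxy)carbene complexes of chromium in THF.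

Step 9
Reactants: 17 (1S)-1-[4-hydroxy-1-methoxy-5,8-bis(methoxymethoxy)naphthalen-2-yl]-4-methylpent-3-en-1-yl 3-methylbut-2-enoate
Product: 18 (1S)-1-[5,8-bis(methoxymethoxy)-1,4-dioxo-1,4-dihydronaphthalen-2-yl]-4-methylpent-3-en-1-yl 3-methylbut-2-enoate
Conditions: (NH4)2Ce(NO3)6 (2.2 equiv), MeCN/H2O, 0 °C
Reagents that add atoms: water (O)
Why: Oxidative demethylation of a para-methoxynaphthol by (NH4)2Ce(NO3)6 should give the 1,4-quinone, after which the electron-poor quinone shields the MOM-bearing ring from further oxidation and the carbinol ester from ionisation.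

Step 10
Reactants: 18 (1S)-1-[5,8-bis(methoxymethoxy)-1,4-dioxo-1,4-dihydronaphthalen-2-yl]-4-methylpent-3-en-1-yl 3-methylbut-2-enoate
Product: 19 alkannin β,β-dimethylacrylate
Conditions: HCl (0.2 M), MeOH/THF, 0 °C to rt
Reagents that add atoms: none
Why: Acid-catalysed acetal exchange (MOM ether cleavage) is assisted by the peri carbonyl groups that hydrogen-bond the freed phenols, so mild acid should suffice and the ester, the alkene and the stereocentre should stay intact.

**Compound list**

1 | 4-methylpent-3-enoic acid | CC(C)=CCC(=O)O | starting material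
2 | N-methoxy-N,4-dimethylpent-3-enamide | CC(C)=CCC(=O)N(C)OC | intermediate
3 | ethynyltrimethylsilane | C#C[Si](C)(C)C | starting material
4 | lithium (trimethylsilyl)acetylide | [Li]C#C[Si](C)(C)C | intermediate
5 | 6-methyl-1-(trimethylsilyl)hept-5-en-1-yn-3-one | CC(C)=CCC(=O)C#C[Si](C)(C)C | intermediate
6 | (3S)-6-methyl-1-(trimethylsilyl)hept-5-en-1-yn-3-ol | CC(C)=CC[C@H](O)C#C[Si](C)(C)C | intermediate
7 | 3-methylbut-2-enoic acid | CC(C)=CC(=O)O | starting material
8 | (3S)-6-methyl-1-(trimethylsilyl)hept-5-en-1-yn-3-yl 3-methylbut-2-enoate | CC(C)=CC[C@H](OC(=O)C=C(C)C)C#C[Si](C)(C)C | intermediate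
9 | (3S)-6-methyl-1-(tributylstannyl)hept-5-en-1-yn-3-yl 3-methylbut-2-enoate | CC(C)=CC[C@H](OC(=O)C=C(C)C)C#C[Sn](CCCC)(CCCC)CCCC | intermediate
10 | hydroquinone | Oc1ccc(O)cc1 | starting material
11 | 1,4-bis(methoxymethoxy)benzene | COCOc1ccc(OCOC)cc1 | intermediate
12 | hexacarbonylchromium | O=C=[Cr](=C=O)(=C=O)(=C=O)(=C=O)=C=O | starting material
13 | 2-lithio-1,4-bis(methoxymethoxy)benzene (aryllithium) | [Li]c1cc(OCOC)ccc1OCOC | intermediate
14 | lithium pentacarbonyl{[2,5-bis(methoxymethoxy)phenyl](oxido)methylidene}chromate (lithium acylchromate) | [Li+].[O-]C(c1cc(OCOC)ccc1OCOC)=[Cr](=C=O)(=C=O)(=C=O)(=C=O)=C=O | intermediate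
15 | pentacarbonyl{[2,5-bis(methoxymethoxy)phenyl](methoxy)methylidene}chromium | COC(c1cc(OCOC)ccc1OCOC)=[Cr](=C=O)(=C=O)(=C=O)(=C=O)=C=O | intermediate
16 | (1S)-1-[4-hydroxy-1-methoxy-5,8-bis(methoxymethoxy)-3-(tributylstannyl)naphthalen-2-yl]-4-methylpent-3-en-1-yl 3-methylbut-2-enoate (C-stannylated naphthol) | CC(C)=CC[C@H](OC(=O)C=C(C)C)c1c([Sn](CCCC)(CCCC)CCCC)c(O)c2c(OCOC)ccc(OCOC)c2c1OC | intermediate
17 | (1S)-1-[4-hydroxy-1-methoxy-5,8-bis(methoxymethoxy)naphthalen-2-yl]-4-methylpent-3-en-1-yl 3-methylbut-2-enoate | CC(C)=CC[C@H](OC(=O)C=C(C)C)c1cc(O)c2c(OCOC)ccc(OCOC)c2c1OC | intermediate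
18 | (1S)-1-[5,8-bis(methoxymethoxy)-1,4-dioxo-1,4-dihydronaphthalen-2-yl]-4-methylpent-3-en-1-yl 3-methylbut-2-enoate | CC(C)=CC[C@H](OC(=O)C=C(C)C)C1=CC(=O)c2c(OCOC)ccc(OCOC)c2C1=O | intermediate
19 | alkannin β,β-dimethylacrylate, (1S)-1-(5,8-dihydroxy-1,4-dioxo-1,4-dihydronaphthalen-2-yl)-4-methylpent-3-en-1-yl 3-methylbut-2-enoate | CC(C)=CC[C@H](OC(=O)C=C(C)C)C1=CC(=O)c2c(O)ccc(O)c2C1=O | target

**Totals**

Total step count: 10. Longest linear sequence: 8 steps (steps 1, 2, 3, 4, 5, 8, 9, 10).

**Steps most likely to fail**

Step 8. After insertion in the intended sense the tin-bearing carbene carbon lies within reach of the trisubstituted alkene (a five-membered ring could form), so intramolecular cyclopropanation may compete with CO insertion. The stannylated vinylketene may also be slow to electrocyclise. The fallback sets out from 9. Protodestannylation with AcOH in THF should give the terminal alkyne (3S)-6-methylhept-5-en-1-yn-3-yl 3-methylbut-2-enoate F1. Benzannulation of F1 with 15 (THF, 50 °C, then air) places the side chain on the chromium-bound carbon, from which the alkene is out of reach (only a four-membered ring could form). This should give the regioisomeric naphthol (1S)-1-[1-hydroxy-4-methoxy-5,8-bis(methoxymethoxy)naphthalen-2-yl]-4-methylpent-3-en-1-yl 3-methylbut-2-enoate F2. Oxidation of F2 with (NH4)2Ce(NO3)6 as in step 9 gives the same quinone, so the fallback comes back to the route at 18.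

Step 3. The C4 methylene of 5 is flanked by the carbonyl and the alkene, so enolisation in the slightly basic alcohol medium may move the double bond into conjugation. Reversible hydrogen transfer may also erode the enantiomeric purity. The fallback sets out from 5 and uses a stoichiometric Midland reduction with B-isopinocampheyl-9-borabicyclo[3.3.1]nonane prepared from (−)-α-pinene ((S)-Alpine-borane), in THF at rt, followed by ethanolamine work-up. Hydride is transferred through a cyclic boat-like transition state without base or alcohol, and the (S)-carbinol is expected by analogy with the sense established for alkynyl alkyl ketones. It comes back at 6.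

Step 5. Fluoride or the stannoxide may cleave the propargylic ester or trigger elimination before the Si–Sn exchange is complete. The fallback sets out from 6 and introduces the tin before the ester. K2CO3 in MeOH should remove the silyl group to give (3S)-6-methylhept-5-en-1-yn-3-ol F3. Double deprotonation (n-BuLi, 2 equiv, THF, −78 °C), Bu3SnCl (1 equiv) and aqueous work-up should give (3S)-6-methyl-1-(tributylstannyl)hept-5-en-1-yn-3-ol F4. Acylation of F4 with 3-methylbut-2-enoic anhydride, DMAP and pyridine in CH2Cl2 avoids free carboxylic acid, which would cleave the Sn–C bond, and comes back at 9.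

**Further compounds**

F1 | step 8 | (3S)-6-methylhept-5-en-1-yn-3-yl 3-methylbut-2-enoate | CC(C)=CC[C@H](OC(=O)C=C(C)C)C#C
F2 | step 8 | (1S)-1-[1-hydroxy-4-methoxy-5,8-bis(methoxymethoxy)naphthalen-2-yl]-4-methylpent-3-en-1-yl 3-methylbut-2-enoate | CC(C)=CC[C@H](OC(=O)C=C(C)C)c1cc(OC)c2c(OCOC)ccc(OCOC)c2c1O
F0 | step 3 | none | none
F3 | step 5 | (3S)-6-methylhept-5-en-1-yn-3-ol | CC(C)=CC[C@H](O)C#C
F4 | step 5 | (3S)-6-methyl-1-(tributylstannyl)hept-5-en-1-yn-3-ol | CC(C)=CC[C@H](O)C#C[Sn](CCCC)(CCCC)CCCC
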